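**Retrosynthetic overview**

1. Indole C2–CH bond: tryptophol 1 and indole-3-carboxaldehyde 2 are joined by an oxa-Pictet–Spengler reaction to racemic pyranoindole 3. This pyran is the only ring the route builds; both indole rings are bought.
2. CH–CH(O) bond (key step): acid ionises the C1–O bond of 3, and the chiral enamine of silyloxyacetaldehyde 4 adds to the ring-opened alkylideneindolenine 5. This gives aldehyde 6 with both stereocentres and opens the pyran again, its oxygen becoming the hydroxyethyl OH.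
3. Aldehyde 6 is reduced in the same flask to alcohol 7; O–Si cleavage then gives Colletotryptin B 8.

Assumption: the SMILES is read as the (2S,3S) isomer (C2 = carbinol carbon, C3 = bis-indolyl methine), and the cation face in step 2 is taken to be set by the choice of TRIP enantiomer.

**Route**

Step 1
Reactants: 1 tryptophol; 2 indole-3-carboxaldehyde
Product: 3 rac-1-(1H-indol-3-yl)-1,3,4,9-tetrahydropyrano[3,4-b]indole
Conditions: p-TsOH·H2O (10 mol%), 4 Å MS, 1,2-dichloroethane, 60 °C; Et3N quench, Et3N-deactivated silica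
Reagents that add atoms: none
Why: Oxa-Pictet–Spengler reaction, in which the acid-activated aldehyde condenses with the tryptophol OH and the indole C2 closes the six-membered pyran; the new stereocentre is left racemic on purpose because step 2 erases it.

Step 2
Reactants: 3 rac-1-(1H-indol-3-yl)-1,3,4,9-tetrahydropyrano[3,4-b]indole; 4 (tert-butyldimethylsilyloxy)acetaldehyde
Product: 7 (2S,3S)-2-[(tert-butyldimethylsilyl)oxy]-3-[3-(2-hydroxyethyl)-1H-indol-2-yl]-3-(1H-indol-3-yl)propan-1-ol, via alkylideneindolenine 5 (not isolated), via silyloxy aldehyde 6 (not isolated)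
Conditions: 4 (3 equiv), (R)-2-[diphenyl(trimethylsilyloxy)methyl]pyrrolidine (20 mol%), TRIP (20 mol%, the enantiomer that gives 3S), toluene, 0 °C; then MeOH, NaBH4, 0 °C
Reagents that add atoms: none
Why: Proposed new method: an enamine-catalysed ring-opening α-alkylation in which the chiral phosphoric acid ionises the doubly indolyl-activated C1–O bond of racemic 3 (a reverse oxa-Pictet–Spengler step) to the planar bis(indolyl)methylium phosphate of 5, erasing the C1 stereocentre; the (E)-enamine of 4 with the (R)-prolinol ether attacks through the face not shielded by the CPh2(OTMS) group, setting C2 as S, while the chiral phosphate, hydrogen-bonded to the indole N–H next to the cationic carbon, screens one face of the ion to set C3 as S; iminium hydrolysis returns the amine and NaBH4 traps aldehyde 6 before it can epimerise or cyclise onto an indole; the closest known reaction type is the SN1-type organocatalytic α-alkylation of aldehydes with diarylmethanols and 3-indolylmethanols, extended here to a cyclic ether as latent cation, an α-silyloxy aldehyde donor and control of both new stereocentres by an amine–phosphate pair.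

Step 3
Reactants: 7 (2S,3S)-2-[(tert-butyldimethylsilyl)oxy]-3-[3-(2-hydroxyethyl)-1H-indol-2-yl]-3-(1H-indol-3-yl)propan-1-ol
Product: 8 Colletotryptin B, (2S,3S)-3-[3-(2-hydroxyethyl)-1H-indol-2-yl]-3-(1H-indol-3-yl)propane-1,2-diol
Conditions: Bu4NF (1.5 equiv), THF, 0 °C → rt
Reagents that add atoms: none
Why: Fluoride-mediated silyl ether cleavage (desilylation) driven by Si–F bond formation; no bond at C2 or C3 is broken, so both stereocentres are retained, and the free indoles and alcohols tolerate the conditions.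

**Compound list**

1 | tryptophol, 2-(1H-indol-3-yl)ethanol | OCCc1c[nH]c2ccccc12 | starting material
2 | indole-3-carboxaldehyde | O=Cc1c[nH]c2ccccc12 | starting material
3 | rac-1-(1H-indol-3-yl)-1,3,4,9-tetrahydropyrano[3,4-b]indole (racemic, no stereodescriptor) | O1CCc2c(C1c1c[nH]c3ccccc13)[nH]c1ccccc21 | intermediate
4 | (tert-butyldimethylsilyloxy)acetaldehyde | O=CCO[Si](C)(C)C(C)(C)C | starting material
5 | 2-{2-[(Z)-(3H-indol-3-ylidene)methyl]-1H-indol-3-yl}ethanol (neutral form; reacts as its N-protonated methylium phosphate, geometry labile) | OCCc1c(/C=C2\C=Nc3ccccc32)[nH]c2ccccc12 | intermediate (not isolated)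
6 | (2S,3S)-2-[(tert-butyldimethylsilyl)oxy]-3-[3-(2-hydroxyethyl)-1H-indol-2-yl]-3-(1H-indol-3-yl)propanal | OCCc1c([C@H](c2c[nH]c3ccccc23)[C@H](O[Si](C)(C)C(C)(C)C)C=O)[nH]c2ccccc12 | intermediate (not isolated)
7 | (2S,3S)-2-[(tert-butyldimethylsilyl)oxy]-3-[3-(2-hydroxyethyl)-1H-indol-2-yl]-3-(1H-indol-3-yl)propan-1-ol | OCCc1c([C@H](c2c[nH]c3ccccc23)[C@H](O[Si](C)(C)C(C)(C)C)CO)[nH]c2ccccc12 | intermediate
8 | Colletotryptin B, (2S,3S)-3-[3-(2-hydroxyethyl)-1H-indol-2-yl]-3-(1H-indol-3-yl)propane-1,2-diol | OCCc1c([C@H](c2c[nH]c3ccccc23)[C@H](O)CO)[nH]c2ccccc12 | target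

**Step count**

Total steps: 3 (step 2 is a one-pot alkylation–reduction). Longest linear sequence: 3 steps, from 1.

**Steps most likely to fail**

1. Step 2 (the proposed new step). The risks are slow ionisation of 3 by the ammonium phosphate, self-aldol of 4, catalyst trapping by the neighbouring indole N–H, and low selectivity at C3. The C2 sense rests on the standard enamine shielding model; the C3 sense rests on the unproven amine–phosphate pairing, and the C3 epimer of 7 would have to be removed by chromatography. The fallback uses only known reaction types, sets out from 1 and comes back to the route at 8. Tryptophol 1 is silylated (TBSCl, imidazole, DMF) to 3-[2-(tert-butyldimethylsilyloxy)ethyl]-1H-indole F1. N-Protection (Boc2O, DMAP, MeCN) gives tert-butyl 3-[2-(tert-butyldimethylsilyloxy)ethyl]-1H-indole-1-carboxylate F2. C2-Lithiation (LiN(i-Pr)2, THF, −78 °C) and DMF give tert-butyl 3-[2-(tert-butyldimethylsilyloxy)ethyl]-2-formyl-1H-indole-1-carboxylate F3. Wittig olefination with Ph3P=CHCHO (toluene, 80 °C) gives tert-butyl 3-[2-(tert-butyldimethylsilyloxy)ethyl]-2-[(E)-3-oxoprop-1-en-1-yl]-1H-indole-1-carboxylate F4. Iminium-catalysed Friedel–Crafts alkylation of indole with F4, using the second-generation MacMillan imidazolidinone (2R,5R)-5-benzyl-2-tert-butyl-3-methylimidazolidin-4-one·TFA (20 mol%, CH2Cl2/i-PrOH, −40 °C), sets C3 and gives tert-butyl 3-[2-(tert-butyldimethylsilyloxy)ethyl]-2-[(1S)-1-(1H-indol-3-yl)-3-oxopropyl]-1H-indole-1-carboxylate F5. D-Proline-catalysed α-aminoxylation with nitrosobenzene (DMSO, rt) sets C2 under catalyst control and gives tert-butyl 2-[(1S,2S)-2-(anilinooxy)-1-(1H-indol-3-yl)-3-oxopropyl]-3-[2-(tert-butyldimethylsilyloxy)ethyl]-1H-indole-1-carboxylate F6. This is reduced in the flask (NaBH4, MeOH) to tert-butyl 2-[(1S,2S)-2-(anilinooxy)-3-hydroxy-1-(1H-indol-3-yl)propyl]-3-[2-(tert-butyldimethylsilyloxy)ethyl]-1H-indole-1-carboxylate F7. N–O cleavage (Zn dust, AcOH) gives tert-butyl 3-[2-(tert-butyldimethylsilyloxy)ethyl]-2-[(1S,2S)-2,3-dihydroxy-1-(1H-indol-3-yl)propyl]-1H-indole-1-carboxylate F8. Bu4NF in THF at 65 °C then removes both the silyl ether and the indole N-Boc group to give 8.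

2. Step 1. Indole-3-carboxaldehyde is a vinylogous formamide and a sluggish electrophile, and the acid-labile product 3 can re-ionise and pick up a second tryptophol to give a tris(indolyl)methane. The fallback sets out from 1 and comes back at 3. Tryptophol 1 is condensed with bought tert-butyl 3-formyl-1H-indole-1-carboxylate, an ordinary aryl aldehyde (p-TsOH·H2O 5 mol%, MgSO4, CH2Cl2, rt), to give tert-butyl 3-(1,3,4,9-tetrahydropyrano[3,4-b]indol-1-yl)-1H-indole-1-carboxylate F9. Its ether is much less prone to ionise. The N-Boc group is then removed under basic conditions that leave the pyran untouched (K2CO3, MeOH, rt) to give 3.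

3. Step 3. The chemistry is reliable, but the very polar triol 8 may be hard to free from tetrabutylammonium salts, and any losses fall on the final compound. The fallback sets out from 3 and comes back at 8. Step 2 is run with bought benzyloxyacetaldehyde in place of 4 under the same catalysts, giving (2S,3S)-2-(benzyloxy)-3-[3-(2-hydroxyethyl)-1H-indol-2-yl]-3-(1H-indol-3-yl)propanal F10. This is reduced in the flask (NaBH4, MeOH) to (2S,3S)-2-(benzyloxy)-3-[3-(2-hydroxyethyl)-1H-indol-2-yl]-3-(1H-indol-3-yl)propan-1-ol F11. Hydrogenolysis (H2 1 atm, Pd/C, that is zerovalent palladium on carbon, EtOH, rt) gives 8 with no salt to remove.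

**Further compounds**

F1 | step 2 | 3-[2-(tert-butyldimethylsilyloxy)ethyl]-1H-indole | CC(C)(C)[Si](C)(C)OCCc1c[nH]c2ccccc12
F2 | step 2 | tert-butyl 3-[2-(tert-butyldimethylsilyloxy)ethyl]-1H-indole-1-carboxylate | CC(C)(C)[Si](C)(C)OCCc1cn(C(=O)OC(C)(C)C)c2ccccc12
F3 | step 2 | tert-butyl 3-[2-(tert-butyldimethylsilyloxy)ethyl]-2-formyl-1H-indole-1-carboxylate | CC(C)(C)[Si](C)(C)OCCc1c(C=O)n(C(=O)OC(C)(C)C)c2ccccc12
F4 | step 2 | tert-butyl 3-[2-(tert-butyldimethylsilyloxy)ethyl]-2-[(E)-3-oxoprop-1-en-1-yl]-1H-indole-1-carboxylate | CC(C)(C)[Si](C)(C)OCCc1c(/C=C/C=O)n(C(=O)OC(C)(C)C)c2ccccc12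
F5 | step 2 | tert-butyl 3-[2-(tert-butyldimethylsilyloxy)ethyl]-2-[(1S)-1-(1H-indol-3-yl)-3-oxopropyl]-1H-indole-1-carboxylate | CC(C)(C)[Si](C)(C)OCCc1c([C@H](c2c[nH]c3ccccc23)CC=O)n(C(=O)OC(C)(C)C)c2ccccc12
F6 | step 2 | tert-butyl 2-[(1S,2S)-2-(anilinooxy)-1-(1H-indol-3-yl)-3-oxopropyl]-3-[2-(tert-butyldimethylsilyloxy)ethyl]-1H-indole-1-carboxylate | CC(C)(C)[Si](C)(C)OCCc1c([C@H](c2c[nH]c3ccccc23)[C@H](ONc2ccccc2)C=O)n(C(=O)OC(C)(C)C)c2ccccc12
F7 | step 2 | tert-butyl 2-[(1S,2S)-2-(anilinooxy)-3-hydroxy-1-(1H-indol-3-yl)propyl]-3-[2-(tert-butyldimethylsilyloxy)ethyl]-1H-indole-1-carboxylate | CC(C)(C)[Si](C)(C)OCCc1c([C@H](c2c[nH]c3ccccc23)[C@H](ONc2ccccc2)CO)n(C(=O)OC(C)(C)C)c2ccccc12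
F8 | step 2 | tert-butyl 3-[2-(tert-butyldimethylsilyloxy)ethyl]-2-[(1S,2S)-2,3-dihydroxy-1-(1H-indol-3-yl)propyl]-1H-indole-1-carboxylate | CC(C)(C)[Si](C)(C)OCCc1c([C@H](c2c[nH]c3ccccc23)[C@H](O)CO)n(C(=O)OC(C)(C)C)c2ccccc12
F9 | step 1 | tert-butyl 3-(1,3,4,9-tetrahydropyrano[3,4-b]indol-1-yl)-1H-indole-1-carboxylate (racemic) | O1CCc2c(C1c1cn(C(=O)OC(C)(C)C)c3ccccc13)[nH]c1ccccc21
F10 | step 3 | (2S,3S)-2-(benzyloxy)-3-[3-(2-hydroxyethyl)-1H-indol-2-yl]-3-(1H-indol-3-yl)propanal | OCCc1c([C@H](c2c[nH]c3ccccc23)[C@H](OCc2ccccc2)C=O)[nH]c2ccccc12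
F11 | step 3 | (2S,3S)-2-(benzyloxy)-3-[3-(2-hydroxyethyl)-1H-indol-2-yl]-3-(1H-indol-3-yl)propan-1-ol | OCCc1c([C@H](c2c[nH]c3ccccc23)[C@H](OCc2ccccc2)CO)[nH]c2ccccc12
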